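**Plan**

Numbering (bisabolane): carbocycle C1–C6 with C1 (CH3, ether O), C2 (OH), C5 (OAc); C7 (CH3, ether O) on C4; chain C8 (ether O)–C9–C10 (Br)–C11 (two CH3, ether O). Rings: oxepane C1–O–C8–C7–C4–C3–C2, tetrahydropyran C7–O–C11–C10–C9–C8.
Retrosynthesis: cut C11–O (bromoetherification by the C7 hydroxyl) and C10=C11 (cross-metathesis); move the oxepane oxygen from C8 back to C7, which gives a 1,8-cineole-type 2-oxabicyclo[2.2.2]octane with a leaving group on C8; then cut C8–C9 (allylboration), C1–O (epoxide opening), C7–CH3 and C7–C8 (Grignard additions), C1=C2 (ring-closing metathesis), C4–C5 (aldol).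
Forward order of rings: cyclohexene (aldol, metathesis), 2-oxabicyclo[2.2.2]octane (epoxidation, epoxide opening), 2-oxabicyclo[3.2.2]nonane by ring expansion, tetrahydropyran by bromoetherification.
Enabling feature: C7, the fully substituted ether carbon of the six-membered ring C1–O–C7–C4–C3–C2, is vicinal to C8, so the ring oxygen can shift from C7 to C8 through an oxiranium ion; the C5 acetate lies 1,3 to C7 on the C5–C6 bridge and can return an oxygen to cationic C7 only on the face the target needs.
Stereochemistry: C4 and C5 from the (R)-oxazolidinone syn aldol; C7 from chelation-controlled methyl addition; C1 and C2 from face-selective epoxidation and anti opening; C8 from anti-chelation allylboration, inverted in the key step; the C7–O bond from acetate delivery; C10 from a chair-like bromoetherification.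

Key step: step 13

**Route**

Step 1
Reactants: 1 (4R)-4-benzyl-1,3-oxazolidin-2-one; 2 pent-4-enoyl chloride
Product: 3 (4R)-4-benzyl-3-(pent-4-enoyl)-1,3-oxazolidin-2-one
Conditions: Et3N, DMAP (cat.), THF, 0 → 23 °C
Reagents that add atoms: none
Why: DMAP-catalysed N-acylation of the oxazolidinone by the acid chloride; no stereocenter is formed.

Step 2
Reactants: 4 3-methylbut-3-en-1-ol
Product: 5 3-methylbut-3-enal
Conditions: Dess–Martin periodinane (DMP), pyridine, CH2Cl2, 0 → 23 °C; filtered solution used at once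
Reagents that add atoms: none
Why: Dess–Martin oxidation under pyridine buffering should give the β,γ-unsaturated aldehyde without moving the double bond into conjugation.

Step 3
Reactants: 3 (4R)-4-benzyl-3-(pent-4-enoyl)-1,3-oxazolidin-2-one; 5 3-methylbut-3-enal
Product: 7 (4R)-4-benzyl-3-[(2R,3S)-3-hydroxy-5-methyl-2-(prop-2-en-1-yl)hex-5-enoyl]-1,3-oxazolidin-2-one, via Z-boron enolate 6 (not isolated)
Conditions: Bu2BOTf, Et3N, CH2Cl2, −78 → 0 °C; then 5, −78 → 0 °C; then pH 7 buffer, MeOH, H2O2, 0 °C
Reagents that add atoms: none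
Why: Evans syn aldol reaction: the Z-boron enolate 6 adds to 5 through a chair (Zimmerman–Traxler) transition state on the enolate face away from the benzyl group, which sets C4 (R) and C5 (S) in the 2,3-syn sense that becomes cis on the ring.

Step 4
Reactants: 7 aldol adduct
Product: 8 (4R)-4-benzyl-3-{[(1R,6S)-6-hydroxy-4-methylcyclohex-3-en-1-yl]carbonyl}-1,3-oxazolidin-2-one
Conditions: second-generation Grubbs catalyst RuCl2(H2IMes)(PCy3)(=CHPh) (5 mol %), CH2Cl2, 40 °C
Reagents that add atoms: none
Why: Ring-closing metathesis of the monosubstituted with the 1,1-disubstituted alkene closes the carbocycle as its trisubstituted C1=C2 alkene with loss of ethene; the stereocenters are not touched.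

Step 5
Reactants: 8 cyclohexene imide
Product: 9 (1R,6S)-6-hydroxy-N-methoxy-N,4-dimethylcyclohex-3-ene-1-carboxamide
Conditions: MeNHOMe·HCl, AlMe3, CH2Cl2, −20 → 23 °C
Reagents that add atoms: N,O-dimethylhydroxylamine hydrochloride (CNOC.Cl)
Why: Weinreb amide formation by aluminium amide aminolysis of the imide, helped by the free β-hydroxyl, releases the auxiliary 1.

Step 6
Reactants: 9 Weinreb amide
Product: 10 1-[(1R,6S)-6-hydroxy-4-methylcyclohex-3-en-1-yl]prop-2-en-1-one
Conditions: CH2=CHMgBr (3 equiv), THF, −78 → 0 °C; cold acidic quench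
Reagents that add atoms: vinylmagnesium bromide (C=C[Mg]Br)
Why: Grignard addition to the Weinreb amide stops at the ketone stage because the chelated tetrahedral adduct survives until the cold acidic quench.

Step 7
Reactants: 10 vinyl ketone
Product: 11 (2R)-2-[(1R,6S)-6-hydroxy-4-methylcyclohex-3-en-1-yl]but-3-en-2-ol
Conditions: MeMgBr (3 equiv), THF–CH2Cl2, −78 °C (inverse addition)
Reagents that add atoms: methylmagnesium bromide (C[Mg]Br)
Why: Chelation-controlled 1,2-addition: magnesium bridges the C5 alkoxide and the ketone oxygen in a chelate cis-fused to the cyclohexene, and methyl enters from its convex face (anti to C3), which sets C7 (R).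

Step 8
Reactants: 11 diol
Product: 12 (1S,6R)-6-[(2R)-2-hydroxybut-3-en-2-yl]-3-methylcyclohex-3-en-1-yl acetate
Conditions: Ac2O, pyridine, DMAP (cat.), CH2Cl2, 0 → 23 °C
Reagents that add atoms: acetic anhydride (CC(=O)OC(C)=O)
Why: Acetylation of the secondary C5 hydroxyl only, the tertiary allylic hydroxyl being too hindered; the acetate is the ester of the target and the neighbouring group of step 13.

Step 9
Reactants: 12 monoacetate
Product: 14 (1R,3R,4R,5S,7R)-3-ethenyl-7-hydroxy-1,3-dimethyl-2-oxabicyclo[2.2.2]octan-5-yl acetate, via trans-epoxide 13 (not isolated)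
Conditions: mCPBA, CH2Cl2, 0 °C; then PPTS (cat.), 23 °C
Reagents that add atoms: mCPBA (O=C(OO)c1cccc(Cl)c1)
Why: Peracid epoxidation of the trisubstituted ring alkene (the vinyl group reacts far more slowly) anti to the axial C5 acetate and the C4 side chain gives 13, and acid lets the C7 hydroxyl open it at the tertiary C1 with inversion, as α-terpineol oxide closes to 2-hydroxy-1,8-cineole, which sets C1 (R) and C2 (R) with the hydroxyl anti to the new ether bond.

Step 10
Reactants: 14 bicyclic alcohol
Product: 15 (1R,3R,4R,5S,7R)-3-ethenyl-1,3-dimethyl-7-[(triethylsilyl)oxy]-2-oxabicyclo[2.2.2]octan-5-yl acetate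
Conditions: TESOTf, 2,6-lutidine, CH2Cl2, −78 → 0 °C
Reagents that add atoms: triethylsilyl triflate (CC[Si](CC)(CC)OS(=O)(=O)C(F)(F)F)
Why: Silylation of the hindered secondary C2 hydroxyl masks it for the sulfonylation in step 13.

Step 11
Reactants: 15 silyl ether
Product: 17 (1R,3S,4R,5S,7R)-3-formyl-1,3-dimethyl-7-[(triethylsilyl)oxy]-2-oxabicyclo[2.2.2]octan-5-yl acetate, via secondary ozonide 16 (not isolated)
Conditions: O3, CH2Cl2, −78 °C; then PPh3, −78 → 23 °C
Reagents that add atoms: ozone (O=[O+][O-])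
Why: Ozonolysis of the vinyl group with reductive work-up gives the aldehyde, which cannot epimerise because C7 is fully substituted.

Step 12
Reactants: 17 aldehyde
Product: 18 (1R,3S,4R,5S,7R)-3-[(1R)-1-hydroxybut-3-en-1-yl]-1,3-dimethyl-7-[(triethylsilyl)oxy]-2-oxabicyclo[2.2.2]octan-5-yl acetate
Conditions: CH2=CHCH2B(pin), toluene, 23 → 40 °C; aqueous work-up
Reagents that add atoms: allylboronic acid pinacol ester (C=CCB1OC(C)(C)C(C)(C)O1)
Why: Uncatalysed allylboration through a closed chair transition state follows the Cornforth (anti-chelation) sense for an α-alkoxy aldehyde: with C=O anti to the C7–O bond, allyl enters on the side of the C7 methyl, away from the cage, which sets C8 (R).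

Step 13
Reactants: 18 homoallylic alcohol
Product: 22 (1R,3S,4S,5R,6S,8R)-4,8-dihydroxy-1,4-dimethyl-3-(prop-2-en-1-yl)-2-oxabicyclo[3.2.2]nonan-6-yl acetate, via triflate 19 (not isolated), via bicyclic oxiranium ion 20 (not isolated), via dioxanylium ion 21 (not isolated)
Conditions: Tf2O, 2,6-di-tert-butyl-4-methylpyridine, CH2Cl2, −78 → 0 °C; then AcOH–H2O–THF (3:1:1), 23 °C
Reagents that add atoms: water (O)
Why: Proposed new method: the triflate 19 ionises with help of the ring oxygen, which is antiperiplanar to the C8–O bond in the least hindered rotamer (H8, not the allyl CH2, then lies over the C2–C3 bridge), and a 3-exo-tet closure gives the oxiranium ion 20; cleavage of its O–C7 bond turns the six-membered ether C1–O–C7–C4–C3–C2 into the seven-membered ether C1–O–C8–C7–C4–C3–C2 and leaves a tertiary cation at C7. The carbonyl oxygen of the C5 acetate captures this cation in a six-membered neighbouring-group closure to the 1,3-dioxan-2-ylium ion 21, which the aqueous acid should hydrolyse to the tertiary alcohol with the acyl group left on the less hindered C5 oxygen, while the same medium removes the triethylsilyl group. The closest known reaction types are the ring expansion of 2-(1-sulfonyloxyalkyl) cyclic ethers through oxiranium ions (tetrahydrofuran to tetrahydropyran, tetrahydropyran to oxepane, usually with Zn(OAc)2 and an external oxygen nucleophile) and the capture of cations by a neighbouring ester as an acyloxonium ion. C8 is set by inversion (8R triflate to 8S ether). C7 (7S) is set by the acetate, which is held on the C5–C6 bridge and reaches only the face of C7 that points to this bridge, whatever the lifetime of the cation. The step needs oxygen participation instead of a 1,2-shift of C4 or CH3, secured by the C8 configuration from step 12, and capture at C7 from the acetate face instead of the open face, secured by the absence of any other nucleophile until 21 has formed.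

Step 14
Reactants: 22 ring-expanded diol
Product: 23 (1R,3S,4S,5R,6S,8R)-4,8-dihydroxy-1,4-dimethyl-3-(3-methylbut-2-en-1-yl)-2-oxabicyclo[3.2.2]nonan-6-yl acetate
Conditions: 2-methylbut-2-ene (co-solvent), second-generation Hoveyda–Grubbs catalyst RuCl2(H2IMes)(=CH-C6H4-2-OiPr) (5 mol %), CH2Cl2, 40 °C
Reagents that add atoms: 2-methylbut-2-ene (CC=C(C)C)
Why: Cross-metathesis of the terminal alkene with 2-methylbut-2-ene installs the trisubstituted C10=C11 alkene; no stereocenter is involved.

Step 15
Reactants: 23 prenyl diol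
Product: 24 (1R,2R,4R,5S,7S,8S,10S)-10-bromo-1,8:7,11-diepoxy-2-hydroxybisabolan-5-yl acetate (CNP0247588.2)
Conditions: 2,4,4,6-tetrabromocyclohexa-2,5-dienone (TBCO), MeNO2, 0 °C
Reagents that add atoms: TBCO (O=C1C(Br)=CC(Br)(Br)C=C1Br)
Why: Bromoetherification (6-endo, Markovnikov): Br+ and the tertiary C7 hydroxyl add anti across C10=C11 through a chair-like transition state with the C–Br bond equatorial and the smaller C7 methyl axial, which closes the tetrahydropyran and should set C10 (S).

**Compound list**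

1 | (4R)-4-benzyl-1,3-oxazolidin-2-one | O=C1N[C@H](Cc2ccccc2)CO1 | starting material
2 | pent-4-enoyl chloride | C=CCCC(Cl)=O | starting material
3 | (4R)-4-benzyl-3-(pent-4-enoyl)-1,3-oxazolidin-2-one | C=CCCC(=O)N1C(=O)OC[C@H]1Cc2ccccc2 | intermediate
4 | 3-methylbut-3-en-1-ol | CC(=C)CCO | starting material
5 | 3-methylbut-3-enal | CC(=C)CC=O | intermediate
6 | (Z)-dibutylboron enolate of 3 (not isolated) | C=CC/C=C(\OB(CCCC)CCCC)N1C(=O)OC[C@H]1Cc2ccccc2 | intermediate
7 | (4R)-4-benzyl-3-[(2R,3S)-3-hydroxy-5-methyl-2-(prop-2-en-1-yl)hex-5-enoyl]-1,3-oxazolidin-2-one | C=C(C)C[C@H](O)[C@@H](CC=C)C(=O)N1C(=O)OC[C@H]1Cc2ccccc2 | intermediate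
8 | (4R)-4-benzyl-3-{[(1R,6S)-6-hydroxy-4-methylcyclohex-3-en-1-yl]carbonyl}-1,3-oxazolidin-2-one | O[C@H]1CC(C)=CC[C@H]1C(=O)N2C(=O)OC[C@H]2Cc3ccccc3 | intermediate
9 | (1R,6S)-6-hydroxy-N-methoxy-N,4-dimethylcyclohex-3-ene-1-carboxamide | O[C@H]1CC(C)=CC[C@H]1C(=O)N(C)OC | intermediate
10 | 1-[(1R,6S)-6-hydroxy-4-methylcyclohex-3-en-1-yl]prop-2-en-1-one | O[C@H]1CC(C)=CC[C@H]1C(=O)C=C | intermediate
11 | (2R)-2-[(1R,6S)-6-hydroxy-4-methylcyclohex-3-en-1-yl]but-3-en-2-ol | O[C@H]1CC(C)=CC[C@H]1[C@](O)(C=C)C | intermediate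
12 | (1S,6R)-6-[(2R)-2-hydroxybut-3-en-2-yl]-3-methylcyclohex-3-en-1-yl acetate | CC(=O)O[C@H]1CC(C)=CC[C@H]1[C@](O)(C=C)C | intermediate
13 | (1S,3S,4R,6R)-4-[(2R)-2-hydroxybut-3-en-2-yl]-1-methyl-7-oxabicyclo[4.1.0]heptan-3-yl acetate (not isolated) | CC(=O)O[C@H]1C[C@]2(C)O[C@@H]2C[C@H]1[C@](O)(C=C)C | intermediate
14 | (1R,3R,4R,5S,7R)-3-ethenyl-7-hydroxy-1,3-dimethyl-2-oxabicyclo[2.2.2]octan-5-yl acetate | CC(=O)O[C@H]1C[C@@]2(C)O[C@@](C=C)(C)[C@@H]1C[C@H]2O | intermediate
15 | (1R,3R,4R,5S,7R)-3-ethenyl-1,3-dimethyl-7-[(triethylsilyl)oxy]-2-oxabicyclo[2.2.2]octan-5-yl acetate | CC(=O)O[C@H]1C[C@@]2(C)O[C@@](C=C)(C)[C@@H]1C[C@H]2O[Si](CC)(CC)CC | intermediate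
16 | 1,2,4-trioxolane (secondary ozonide) of the vinyl group of 15, mixture at the new ring carbon (not isolated) | CC(=O)O[C@H]1C[C@@]2(C)O[C@@](C3OCOO3)(C)[C@@H]1C[C@H]2O[Si](CC)(CC)CC | intermediate
17 | (1R,3S,4R,5S,7R)-3-formyl-1,3-dimethyl-7-[(triethylsilyl)oxy]-2-oxabicyclo[2.2.2]octan-5-yl acetate | CC(=O)O[C@H]1C[C@@]2(C)O[C@@](C=O)(C)[C@@H]1C[C@H]2O[Si](CC)(CC)CC | intermediate
18 | (1R,3S,4R,5S,7R)-3-[(1R)-1-hydroxybut-3-en-1-yl]-1,3-dimethyl-7-[(triethylsilyl)oxy]-2-oxabicyclo[2.2.2]octan-5-yl acetate | CC(=O)O[C@H]1C[C@@]2(C)O[C@@]([C@H](O)CC=C)(C)[C@@H]1C[C@H]2O[Si](CC)(CC)CC | intermediate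
19 | C8 trifluoromethanesulfonate of 18 (not isolated) | CC(=O)O[C@H]1C[C@@]2(C)O[C@@]([C@H](OS(=O)(=O)C(F)(F)F)CC=C)(C)[C@@H]1C[C@H]2O[Si](CC)(CC)CC | intermediate
20 | bicyclic oxiranium ion, O bonded to C1, C7 and C8 (not isolated) | CC(=O)O[C@H]1C[C@@]2(C)[O+]3[C@@H](CC=C)[C@]3(C)[C@@H]1C[C@H]2O[Si](CC)(CC)CC | intermediate
21 | 2-methyl-1,3-dioxan-2-ylium ion bridging the C5 and C7 oxygens (not isolated) | CC1=[O+][C@H]2C[C@@]3(C)O[C@@H](CC=C)[C@](O1)(C)[C@@H]2C[C@H]3O[Si](CC)(CC)CC | intermediate
22 | (1R,3S,4S,5R,6S,8R)-4,8-dihydroxy-1,4-dimethyl-3-(prop-2-en-1-yl)-2-oxabicyclo[3.2.2]nonan-6-yl acetate | CC(=O)O[C@H]1C[C@@]2(C)O[C@@H](CC=C)[C@](O)(C)[C@@H]1C[C@H]2O | intermediate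
23 | (1R,3S,4S,5R,6S,8R)-4,8-dihydroxy-1,4-dimethyl-3-(3-methylbut-2-en-1-yl)-2-oxabicyclo[3.2.2]nonan-6-yl acetate | CC(=O)O[C@H]1C[C@@]2(C)O[C@@H](CC=C(C)C)[C@](O)(C)[C@@H]1C[C@H]2O | intermediate
24 | (1R,2R,4R,5S,7S,8S,10S)-10-bromo-1,8:7,11-diepoxy-2-hydroxybisabolan-5-yl acetate (CNP0247588.2) | CC(=O)O[C@H]1C[C@@]2(C)O[C@H]3C[C@H](Br)C(C)(C)O[C@@]3(C)[C@@H]1C[C@H]2O | target

**Count**

Total steps: 15. Longest linear sequence: 14 (steps 1 and 3–15; step 2 is a one-step branch).

**Steps most likely to fail**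

1. Step 13 (bears the label "Proposed new method:"). After the oxygen shift, cationic C7 may be intercepted on its open face (triflate return, adventitious water) or lose a proton before the acetate closes the dioxanylium ring, and on hydrolysis the acetyl group may stay on the tertiary oxygen. Fallback with known chemistry only, without an oxygen shift, from 12 back to 22: silylation of the tertiary hydroxyl with TESOTf gives the triethylsilyl ether F1; mCPBA epoxidises the ring alkene anti to the acetate to the epoxide F2; ozonolysis of the vinyl group gives the aldehyde F3; reagent-controlled allylboration with the enantiomer of Ipc2B(allyl) that adds to the Si face of the aldehyde gives the (S)-homoallylic alcohol F4; camphorsulfonic acid then lets this hydroxyl open the epoxide at the tertiary C1 with inversion, which closes the seven-membered ether directly as the bridged silyl ether F5; AcOH–H2O–THF removes the silyl group and returns to 22.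

2. Step 15. Br+ may be delivered to either face of C10=C11, and the hydroxyl may close at C10 (5-exo) instead of C11. Fallback from 23 back to 24: cyclisation with Hg(O2CCF3)2 in MeNO2 is reversible, so the chair with the equatorial C10–Hg bond should be reached under thermodynamic control; exchange with aqueous KBr gives the alkylmercuric bromide F6; Br2 and LiBr in pyridine then replace mercury by bromine with retention and give 24.

3. Step 7. Conjugate addition to the vinyl ketone, oxa-Michael closure of the C5 alkoxide onto it, or attack outside the chelate would erode the yield and the C7 configuration. Fallback from 9 back to 11, with the order of the two additions and the control element exchanged: MeMgBr gives the methyl ketone F7; TBSOTf and 2,6-lutidine give its silyl ether F8, which cannot chelate; CH2=CHMgBr with CeCl3 adds under Felkin–Anh control (C5 anti to the nucleophile) to give the tertiary alcohol F9 with the same C7 configuration; Bu4NF removes the silyl group and returns to 11.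

**Further compounds**

F1 | step 13 | (1S,6R)-3-methyl-6-{(2R)-2-[(triethylsilyl)oxy]but-3-en-2-yl}cyclohex-3-en-1-yl acetate | CC(=O)O[C@H]1CC(C)=CC[C@H]1[C@](O[Si](CC)(CC)CC)(C=C)C
F2 | step 13 | 1,2-epoxide of F1, anti to the acetate | CC(=O)O[C@H]1C[C@]2(C)O[C@@H]2C[C@H]1[C@](O[Si](CC)(CC)CC)(C=C)C
F3 | step 13 | aldehyde from ozonolysis of F2 | CC(=O)O[C@H]1C[C@]2(C)O[C@@H]2C[C@H]1[C@](O[Si](CC)(CC)CC)(C=O)C
F4 | step 13 | (S)-homoallylic alcohol from F3 | CC(=O)O[C@H]1C[C@]2(C)O[C@@H]2C[C@H]1[C@](O[Si](CC)(CC)CC)([C@@H](O)CC=C)C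
F5 | step 13 | 22 as its triethylsilyl ether at the tertiary oxygen | CC(=O)O[C@H]1C[C@@]2(C)O[C@@H](CC=C)[C@](O[Si](CC)(CC)CC)(C)[C@@H]1C[C@H]2O
F6 | step 15 | 24 with HgBr in place of Br at C10 | CC(=O)O[C@H]1C[C@@]2(C)O[C@H]3C[C@H]([Hg]Br)C(C)(C)O[C@@]3(C)[C@@H]1C[C@H]2O
F7 | step 7 | 1-[(1R,6S)-6-hydroxy-4-methylcyclohex-3-en-1-yl]ethan-1-one | O[C@H]1CC(C)=CC[C@H]1C(C)=O
F8 | step 7 | tert-butyldimethylsilyl ether of F7 | C[Si](C)(C(C)(C)C)O[C@H]1CC(C)=CC[C@H]1C(C)=O
F9 | step 7 | tert-butyldimethylsilyl ether of 11 at the secondary oxygen | C[Si](C)(C(C)(C)C)O[C@H]1CC(C)=CC[C@H]1[C@](O)(C=C)C
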